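Ring A is the cyclohexane C1–C5/C10 (seco-labdane numbering), the lactone is C19(=O)–O–C6 and C9 is the side-chain ketone. Ring A is disconnected at C1–C2 and C5–C10: an intramolecular Diels–Alder reaction of an acyclic dienyl methacrylate, tethered as the ester of O6, closes both bonds at once and sets the vicinal C5 and quaternary C10 stereocentres. The feature exploited is the 1,4-relationship of O6 and the C9 carbonyl across C5–C10: the cycloadduct is a temporary trans-fused C9–O6 γ-lactone, which, after C4 methylation, a furylethyllithium opens to the C9 ketone while O6 relactonises onto C19. The C7 acetoxy ketone is unmasked last from an allylic silyl ether.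

Key step: step 7

Atom numbering used below: C1–C3 ring CH2; C4 (Me-18 and lactone carbonyl C19); C5 ring-fusion CH; C6 CH–O; C7 CH–OAc; C8 acetyl C=O (Me-17); C9 ketone; C10 (Me-20); C11, C12 CH2; furan C13–C16.

Assumption: the (S,S) antipode of ProPhenol is taken as the one whose induction is matched with Felkin–Anh addition to aldehyde 3 (its enantiomer would be used otherwise); 1, 4, 6, 9 and 14 are taken as catalogue chemicals.

Step 1
Reactants: 1 (R)-but-3-ene-1,2-diol
Product: 2 (R)-1,2-bis(triethylsilyloxy)but-3-ene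
Conditions: Et3SiCl (2.3 equiv), imidazole, CH2Cl2, 0 °C to rt
Reagents that add atoms: chlorotriethylsilane, CC[Si](Cl)(CC)CC
Why: Standard silylation of both hydroxyl groups, which leaves the C7 stereocentre untouched.

Step 2
Reactants: 2 (R)-1,2-bis(triethylsilyloxy)but-3-ene
Product: 3 (R)-2-(triethylsilyloxy)but-3-enal
Conditions: (COCl)2, DMSO, CH2Cl2, –78 to –40 °C; Et3N, –78 °C; cold work-up, used crude
Reagents that add atoms: none
Why: Swern oxidation in which the chlorosulfonium salt cleaves and oxidises the primary triethylsilyl ether selectively while the secondary one survives; the cold work-up limits epimerisation and double-bond migration of the α-silyloxy aldehyde.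

Step 3
Reactants: 3 (R)-2-(triethylsilyloxy)but-3-enal; 4 methyl propiolate
Product: 5 methyl (4S,5R)-4-hydroxy-5-(triethylsilyloxy)hept-6-en-2-ynoate
Conditions: Me2Zn (3 equiv), (S,S)-ProPhenol [2,6-bis{[2-(hydroxydiphenylmethyl)pyrrolidin-1-yl]methyl}-4-methylphenol, 20 mol %], Ph3PO (40 mol %), toluene, 0 to 4 °C
Reagents that add atoms: none
Why: Catalytic asymmetric alkynylation of the aldehyde by the zinc alkynylide of the propiolate; the new C6 carbinol should form anti to the C7 silyl ether by Felkin–Anh attack on the non-chelating α-silyloxy aldehyde, reinforced by the dinuclear zinc–ligand complex.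

Step 4
Reactants: 5 methyl (4S,5R)-4-hydroxy-5-(triethylsilyloxy)hept-6-en-2-ynoate; 6 methacryloyl chloride
Product: 7 methyl (4S,5R)-4-(methacryloyloxy)-5-(triethylsilyloxy)hept-6-en-2-ynoate
Conditions: i-Pr2NEt, DMAP (cat.), CH2Cl2, –20 °C
Reagents that add atoms: none
Why: O-acylation of the propargylic alcohol at low temperature, so that base-induced isomerisation of the γ-hydroxy ynoate is avoided; it installs the dienophile and the tether without touching a stereocentre.

Step 5
Reactants: 7 methyl (4S,5R)-4-(methacryloyloxy)-5-(triethylsilyloxy)hept-6-en-2-ynoate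
Product: 8 methyl (2E,4S,5R)-4-(methacryloyloxy)-2-(tributylstannyl)-5-(triethylsilyloxy)hepta-2,6-dienoate
Conditions: Bu3SnH (1.05 equiv), Pd(PPh3)4 (2 mol %), THF, 0 °C
Reagents that add atoms: tributyltin hydride, CCCC[SnH](CCCC)CCCC
Why: Palladium-catalysed syn-hydrostannation of the ynoate places tin on the carbon α to the ester and hydrogen on C5, so C6 ends cis to the ester; the alkyne should react far faster than the methacrylate or the terminal alkene.

Step 6
Reactants: 8 methyl (2E,4S,5R)-4-(methacryloyloxy)-2-(tributylstannyl)-5-(triethylsilyloxy)hepta-2,6-dienoate; 9 iodoethene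
Product: 10 methyl (2Z,4S,5R)-2-ethenyl-4-(methacryloyloxy)-5-(triethylsilyloxy)hepta-2,6-dienoate
Conditions: copper thiophene-2-carboxylate Cu(O2CC4H3S) (1.5 equiv), NMP, 0 °C to rt; product kept cold and used at once
Reagents that add atoms: none
Why: Copper-mediated Stille-type coupling (tin-to-copper transmetalation, then coupling with the vinyl iodide) proceeds with retention of alkene geometry, and the palladium-free conditions avoid ionisation of the allylic methacrylate.

Step 7
Reactants: 10 methyl (2Z,4S,5R)-2-ethenyl-4-(methacryloyloxy)-5-(triethylsilyloxy)hepta-2,6-dienoate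
Product: 11 methyl (3S,3aR,7aS)-7a-methyl-1-oxo-3-[(1R)-1-(triethylsilyloxy)prop-2-en-1-yl]-1,3,3a,6,7,7a-hexahydro-2-benzofuran-4-carboxylate (trans-fused lactone)
Conditions: toluene (0.005 M), BHT (0.1 equiv), 170 °C, sealed tube
Reagents that add atoms: none
Why: Thermal, concerted asynchronous [4+2] cycloaddition of the 2-(methoxycarbonyl)diene C2=C3–C4=C5 onto the methacrylate C1=C10, a type 1 intramolecular Diels–Alder reaction whose closest precedent is the cyclisation of ester-linked 1,3,8-nonatrienes (pentadienyl acrylates and fumarates). Two rings close: the cyclohexene (ring A) by the cycloaddition and the five-membered lactone O6–C9(=O)–C10–C5–C6 as the ring fused through the three-atom tether, which also fixes the regiochemistry (C5 to C10, C2 to C1). C5 is set by the C6 stereocentre: allylic 1,3-strain against the cis ester on C4 holds H6 in the diene plane, so O6 and the tethered dienophile sit on one diene face and the C7 side chain on the other. C10 is set by the mode of ring fusion: from that rotamer the short ester bridge reaches C10 best when the C9 carbonyl is exo, and C1 carries no Z substituent that could favour an endo tether, so the trans-fused lactone (C6 and C9 trans on ring A, Me-20 axial and cis to C6) is expected. The step therefore needs π-facial selectivity and trans over cis fusion, both secured by the C4 ester together with the C6 configuration, and it needs cyclisation to outrun dimerisation of the electron-poor diene, which high dilution and BHT should secure.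

Step 8
Reactants: 11 methyl (3S,3aR,7aS)-7a-methyl-1-oxo-3-[(1R)-1-(triethylsilyloxy)prop-2-en-1-yl]-1,3,3a,6,7,7a-hexahydro-2-benzofuran-4-carboxylate
Product: 13 methyl (3S,3aS,4S,7aS)-4,7a-dimethyl-1-oxo-3-[(1R)-1-(triethylsilyloxy)prop-2-en-1-yl]octahydro-2-benzofuran-4-carboxylate, via potassium ester enolate 12 (not isolated)
Conditions: K[(s-Bu)3BH] (1.1 equiv), THF, –78 °C; then MeI (5 equiv), DMPU, –78 to 0 °C
Reagents that add atoms: iodomethane, CI
Why: Reductive alkylation (conjugate hydride addition to the enoate at C3, then C-methylation of the enolate); iodomethane should approach C4 from the face anti to the axial Me-20 on C10 (1,3-diaxial shielding, as in resin-acid C4 alkylations), leaving the ester axial and cis to Me-20 and C6, while the hindered non-enolisable lactone is not reduced at –78 °C.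

Step 9
Reactants: 14 2-(furan-3-yl)ethanol
Product: 15 3-(2-iodoethyl)furan
Conditions: I2, PPh3, imidazole, CH2Cl2, 0 °C
Reagents that add atoms: iodine, II
Why: Appel-type iodination of a primary alcohol under neutral conditions that the furan tolerates.

Step 10
Reactants: 13 methyl (3S,3aS,4S,7aS)-4,7a-dimethyl-1-oxo-3-[(1R)-1-(triethylsilyloxy)prop-2-en-1-yl]octahydro-2-benzofuran-4-carboxylate; 15 3-(2-iodoethyl)furan
Product: 19 (3S,3aR,4S,7aS)-4-[3-(furan-3-yl)propanoyl]-3-[(1R)-1-hydroxyprop-2-en-1-yl]-4,7a-dimethylhexahydro-2-benzofuran-1(3H)-one, via 2-(furan-3-yl)ethyllithium 16 (not isolated), via lithium keto-alkoxide 17 (not isolated), via triethylsilyl ether 18 (not isolated)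
Conditions: 15 (1.05 equiv), t-BuLi (2.1 equiv), Et2O, –78 °C; add to 13, THF, –78 °C; warm to 0 °C; then 1 M HCl, THF–MeOH, rt
Reagents that add atoms: none
Why: Lithium–iodine exchange and single addition of the alkyllithium to the non-enolisable lactone (the tetrahedral adduct persists at –78 °C and the axial neopentyl methyl ester is inert); on warming the adduct opens to the C9 ketone and the freed C6 alkoxide attacks the C19 ester (translactonisation to the cis-fused γ-lactone, no stereocentre altered), and the acid then removes the silyl ether.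

Step 11
Reactants: 19 (3S,3aR,4S,7aS)-4-[3-(furan-3-yl)propanoyl]-3-[(1R)-1-hydroxyprop-2-en-1-yl]-4,7a-dimethylhexahydro-2-benzofuran-1(3H)-one
Product: 20 (1R)-1-[(3S,3aR,4S,7aS)-4-[3-(furan-3-yl)propanoyl]-4,7a-dimethyl-1-oxooctahydro-2-benzofuran-3-yl]prop-2-en-1-yl acetate
Conditions: Ac2O, pyridine, DMAP (cat.), CH2Cl2, 0 °C to rt
Reagents that add atoms: acetic anhydride, CC(=O)OC(C)=O
Why: Acetylation of the only free hydroxyl group (O7) with retention at C7.

Step 12
Reactants: 20 (1R)-1-[(3S,3aR,4S,7aS)-4-[3-(furan-3-yl)propanoyl]-4,7a-dimethyl-1-oxooctahydro-2-benzofuran-3-yl]prop-2-en-1-yl acetate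
Product: 21 (1S)-1-[(3S,3aR,4S,7aS)-4-[3-(furan-3-yl)propanoyl]-4,7a-dimethyl-1-oxooctahydro-2-benzofuran-3-yl]-2-oxopropyl acetate (target)
Conditions: PdCl2(C12H10N2O) [PdCl2 complex of 2-(4,5-dihydro-1,3-oxazol-2-yl)quinoline, 5 mol %], AgSbF6 (12 mol %), aq. t-BuOOH, CH2Cl2, 0 °C to rt
Reagents that add atoms: tert-butyl hydroperoxide, CC(C)(C)OO
Why: Wacker-type Markovnikov oxidation of the terminal alkene to the methyl ketone in its peroxide-mediated form, which is the variant suited to allylic acetates; the C7 stereocentre is not involved.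

Compound list
1 | (R)-but-3-ene-1,2-diol | O[C@H](C=C)CO | starting material
2 | (R)-1,2-bis(triethylsilyloxy)but-3-ene | CC[Si](CC)(CC)O[C@H](C=C)CO[Si](CC)(CC)CC | intermediate
3 | (R)-2-(triethylsilyloxy)but-3-enal | CC[Si](CC)(CC)O[C@H](C=C)C=O | intermediate
4 | methyl propiolate | C#CC(=O)OC | starting material
5 | methyl (4S,5R)-4-hydroxy-5-(triethylsilyloxy)hept-6-en-2-ynoate | CC[Si](CC)(CC)O[C@H](C=C)[C@@H](O)C#CC(=O)OC | intermediate
6 | methacryloyl chloride | C=C(C)C(Cl)=O | starting material
7 | methyl (4S,5R)-4-(methacryloyloxy)-5-(triethylsilyloxy)hept-6-en-2-ynoate | CC[Si](CC)(CC)O[C@H](C=C)[C@@H](OC(=O)C(C)=C)C#CC(=O)OC | intermediate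
8 | methyl (2E,4S,5R)-4-(methacryloyloxy)-2-(tributylstannyl)-5-(triethylsilyloxy)hepta-2,6-dienoate | CC[Si](CC)(CC)O[C@H](C=C)[C@@H](OC(=O)C(C)=C)/C=C(/[Sn](CCCC)(CCCC)CCCC)C(=O)OC | intermediate
9 | iodoethene (vinyl iodide) | C=CI | starting material
10 | methyl (2Z,4S,5R)-2-ethenyl-4-(methacryloyloxy)-5-(triethylsilyloxy)hepta-2,6-dienoate | CC[Si](CC)(CC)O[C@H](C=C)[C@@H](OC(=O)C(C)=C)/C=C(/C=C)C(=O)OC | intermediate
11 | methyl (3S,3aR,7aS)-7a-methyl-1-oxo-3-[(1R)-1-(triethylsilyloxy)prop-2-en-1-yl]-1,3,3a,6,7,7a-hexahydro-2-benzofuran-4-carboxylate | CC[Si](CC)(CC)O[C@H](C=C)[C@H]1OC(=O)[C@@]2(C)CCC=C(C(=O)OC)[C@H]12 | intermediate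
12 | potassium ester enolate (C4=C19 enolate of the C3-reduced ester of 11) | CC[Si](CC)(CC)O[C@H](C=C)[C@H]1OC(=O)[C@@]2(C)CCCC(=C([O-])OC)[C@H]12.[K+] | intermediate
13 | methyl (3S,3aS,4S,7aS)-4,7a-dimethyl-1-oxo-3-[(1R)-1-(triethylsilyloxy)prop-2-en-1-yl]octahydro-2-benzofuran-4-carboxylate | CC[Si](CC)(CC)O[C@H](C=C)[C@H]1OC(=O)[C@@]2(C)CCC[C@](C)(C(=O)OC)[C@H]12 | intermediate
14 | 2-(furan-3-yl)ethanol | OCCc1ccoc1 | starting material
15 | 3-(2-iodoethyl)furan | ICCc1ccoc1 | intermediate
16 | 2-(furan-3-yl)ethyllithium | [Li]CCc1ccoc1 | intermediate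
17 | lithium salt of methyl (1S,2R,3S)-3-[3-(furan-3-yl)propanoyl]-1,3-dimethyl-2-[(1S,2R)-1-oxido-2-(triethylsilyloxy)but-3-en-1-yl]cyclohexane-1-carboxylate | CC[Si](CC)(CC)O[C@H](C=C)[C@@H]([O-])[C@H]1[C@@](C)(C(=O)OC)CCC[C@]1(C)C(=O)CCc2ccoc2.[Li+] | intermediate
18 | (3S,3aR,4S,7aS)-4-[3-(furan-3-yl)propanoyl]-4,7a-dimethyl-3-[(1R)-1-(triethylsilyloxy)prop-2-en-1-yl]hexahydro-2-benzofuran-1(3H)-one | CC[Si](CC)(CC)O[C@H](C=C)[C@H]1OC(=O)[C@@]2(C)CCC[C@](C)(C(=O)CCc3ccoc3)[C@@H]12 | intermediate
19 | (3S,3aR,4S,7aS)-4-[3-(furan-3-yl)propanoyl]-3-[(1R)-1-hydroxyprop-2-en-1-yl]-4,7a-dimethylhexahydro-2-benzofuran-1(3H)-one | O[C@H](C=C)[C@H]1OC(=O)[C@@]2(C)CCC[C@](C)(C(=O)CCc3ccoc3)[C@@H]12 | intermediate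
20 | (1R)-1-[(3S,3aR,4S,7aS)-4-[3-(furan-3-yl)propanoyl]-4,7a-dimethyl-1-oxooctahydro-2-benzofuran-3-yl]prop-2-en-1-yl acetate | CC(=O)O[C@H](C=C)[C@H]1OC(=O)[C@@]2(C)CCC[C@](C)(C(=O)CCc3ccoc3)[C@@H]12 | intermediate
21 | (1S)-1-[(3S,3aR,4S,7aS)-4-[3-(furan-3-yl)propanoyl]-4,7a-dimethyl-1-oxooctahydro-2-benzofuran-3-yl]-2-oxopropyl acetate | CC(=O)O[C@H](C(C)=O)[C@H]1OC(=O)[C@@]2(C)CCC[C@](C)(C(=O)CCc3ccoc3)[C@@H]12 | target

Total step count: 12. Longest linear sequence: 11 steps (steps 1–8 and 10–12; step 9 is a one-step side branch).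

Steps most likely to fail

Step 7. The ester tether may resist the s-cis conformation that the cyclisation needs, so that diene dimerisation or acrylate polymerisation outruns ring closure, or the ring fusion may be poorly controlled (cis- and trans-fused adducts together). The fallback sets out from 5 and returns at 11, and it uses a doubly activated dienophile whose extra activating group is removed afterwards. Alcohol 5 is esterified (DCC, DMAP) with the known half ester (2E)-4-tert-butoxy-2-methyl-4-oxobut-2-enoic acid to give the mixed mesaconate F1. Hydrostannation as in step 5 gives the stannane F2, and coupling with 9 as in step 6 gives the triene F3. Its E-configured, fumarate-type dienophile should cyclise in toluene at about 110 °C with the terminal ester endo and the tether exo, giving the trans-fused adduct F4, which carries a tert-butyl ester on C1 cis to Me-20. TMSOTf and 2,6-lutidine free the acid F5. Barton decarboxylation (N-hydroxypyridine-2-thione ester, t-BuSH, visible light) then removes the extra carbon and gives 11.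

Step 10. The tetrahedral adduct may collapse early, which leads to over-addition at the new ketone, or the hindered lactone carbonyl may be attacked too slowly, so that unreacted alkyllithium survives to the warming stage. The fallback sets out from 13 and returns at 18. Me3Al and N,O-dimethylhydroxylamine hydrochloride (CH2Cl2, 0 °C to rt) open the strained lactone to the hydroxy Weinreb amide F6, and PPTS in warm toluene closes O6 onto C19 to give the Weinreb amide lactone F7. Reagent 16 (made as in step 10) adds once to F7 at –78 °C through the chelated tetrahedral intermediate and gives 18, which acid desilylates to 19 as before.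

Step 12. The electron-rich furan may be oxidised competitively by the peroxide, or the acetate may be lost by allylic transposition or anti-Markovnikov oxidation. The fallback sets out from 20 and returns at 21. Mukaiyama hydration (Co(acac)2 cat., PhSiH3, O2, i-PrOH) adds water in the Markovnikov sense through a radical pathway and gives the secondary alcohol F8 as a mixture of C8 epimers. This is oxidised at once with Dess–Martin periodinane, before the acetyl group can migrate, to give 21.

Further compounds
F1 | step 7 | methyl (4S,5R)-4-{[(2E)-4-tert-butoxy-2-methyl-4-oxobut-2-enoyl]oxy}-5-(triethylsilyloxy)hept-6-en-2-ynoate | CC[Si](CC)(CC)O[C@H](C=C)[C@@H](OC(=O)/C(C)=C/C(=O)OC(C)(C)C)C#CC(=O)OC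
F2 | step 7 | methyl (2E,4S,5R)-4-{[(2E)-4-tert-butoxy-2-methyl-4-oxobut-2-enoyl]oxy}-2-(tributylstannyl)-5-(triethylsilyloxy)hepta-2,6-dienoate | CC[Si](CC)(CC)O[C@H](C=C)[C@@H](OC(=O)/C(C)=C/C(=O)OC(C)(C)C)/C=C(/[Sn](CCCC)(CCCC)CCCC)C(=O)OC
F3 | step 7 | methyl (2Z,4S,5R)-4-{[(2E)-4-tert-butoxy-2-methyl-4-oxobut-2-enoyl]oxy}-2-ethenyl-5-(triethylsilyloxy)hepta-2,6-dienoate | CC[Si](CC)(CC)O[C@H](C=C)[C@@H](OC(=O)/C(C)=C/C(=O)OC(C)(C)C)/C=C(/C=C)C(=O)OC
F4 | step 7 | trans-fused cycloadduct of F3, the analogue of 11 with a tert-butoxycarbonyl group on C1 cis to Me-20 | CC[Si](CC)(CC)O[C@H](C=C)[C@H]1OC(=O)[C@@]2(C)[C@H](C(=O)OC(C)(C)C)CC=C(C(=O)OC)[C@H]12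
F5 | step 7 | C1 carboxylic acid obtained from F4 | CC[Si](CC)(CC)O[C@H](C=C)[C@H]1OC(=O)[C@@]2(C)[C@H](C(=O)O)CC=C(C(=O)OC)[C@H]12
F6 | step 10 | methyl (1S,2R,3S)-2-[(1S,2R)-1-hydroxy-2-(triethylsilyloxy)but-3-en-1-yl]-3-[methoxy(methyl)carbamoyl]-1,3-dimethylcyclohexane-1-carboxylate | CC[Si](CC)(CC)O[C@H](C=C)[C@@H](O)[C@H]1[C@@](C)(C(=O)OC)CCC[C@]1(C)C(=O)N(C)OC
F7 | step 10 | (3S,3aR,4S,7aS)-N-methoxy-N,4,7a-trimethyl-1-oxo-3-[(1R)-1-(triethylsilyloxy)prop-2-en-1-yl]octahydro-2-benzofuran-4-carboxamide | CC[Si](CC)(CC)O[C@H](C=C)[C@H]1OC(=O)[C@@]2(C)CCC[C@](C)(C(=O)N(C)OC)[C@@H]12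
F8 | step 12 | (1R)-1-[(3S,3aR,4S,7aS)-4-[3-(furan-3-yl)propanoyl]-4,7a-dimethyl-1-oxooctahydro-2-benzofuran-3-yl]-2-hydroxypropyl acetate, both C8 epimers | CC(=O)O[C@H](C(C)O)[C@H]1OC(=O)[C@@]2(C)CCC[C@](C)(C(=O)CCc3ccoc3)[C@@H]12
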